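The 22-membered macrocycle is opened at the CH2–CH2 bond that joins the allylic carbon of the (Z)-alkene to its saturated neighbour on the carbinol side. That bond is made in the ring-closing step by intramolecular SN2 alkylation: a phenylsulfonyl-stabilised carbanion at the end of the six-carbon arm of ring B (the pyrogallol ring) displaces chloride from the (Z)-allylic chloride that ends the eight-carbon arm of ring A (the resorcinol ring). The step exploits the allylic activation of that carbon by the cis C=C, whose geometry is set beforehand by Lindlar reduction. The precursor is a fully silylated seco diaryl ether assembled by Chan–Lam coupling; the sulfone is then removed reductively.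

Key step: step 13

Remark: TBS = tert-butyldimethylsilyl. The chain is numbered C1′ (carbinol carbon on ring B) to C14′ (benzylic CH2 on ring A), so the alkene is C8′=C9′ and the bond made in step 13 is C6′–C7′. The sulfonyl-bearing C6′ of 26 forms as both epimers, which is immaterial because step 14 removes the sulfone.

Step 1
Reactants: 1 methyl gallate (methyl 3,4,5-trihydroxybenzoate)
Product: 2 methyl 3,5-bis[(tert-butyldimethylsilyl)oxy]-4-hydroxybenzoate
Conditions: TBSCl (2.05 equiv), imidazole, DMF, 0 → 25 °C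
Reagents that add atoms: tert-butyldimethylsilyl chloride `CC(C)(C)[Si](C)(C)Cl`
Why: Phenol silylation in which base-mediated O-to-O silyl migration between neighbouring oxygens should funnel the bis-silyl ether to the 3,5-isomer, leaving free the 4-OH that is most acidic (para to the ester) and flanked on both sides.

Step 2
Reactants: 3 3,5-dibromophenol
Product: 4 tert-butyl(3,5-dibromophenoxy)dimethylsilane
Conditions: TBSCl, imidazole, CH2Cl2, 25 °C
Reagents that add atoms: tert-butyldimethylsilyl chloride `CC(C)(C)[Si](C)(C)Cl`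
Why: Routine O-silylation of an unhindered phenol.

Step 3
Reactants: 4 tert-butyl(3,5-dibromophenoxy)dimethylsilane
Product: 7 {3-bromo-5-[(tert-butyldimethylsilyl)oxy]phenyl}boronic acid, via aryllithium 5 (not isolated), via lithium aryl(triisopropoxy)borate 6 (not isolated)
Conditions: n-BuLi (1.0 equiv), Et2O, −78 °C; B(Oi-Pr)3, −78 → 0 °C; 1 M HCl, 0 °C
Reagents that add atoms: triisopropyl borate `CC(C)OB(OC(C)C)OC(C)C`; water `O`; n-butyllithium `[Li]CCCC` (lithium held only in 5 and 6)
Why: Bromine–lithium exchange stops after one C–Br bond because the second exchange would build a dianion, and borate quench with mild acid hydrolysis should give the boronic acid with the meta silyl ether untouched.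

Step 4
Reactants: 2 methyl 3,5-bis[(tert-butyldimethylsilyl)oxy]-4-hydroxybenzoate; 7 {3-bromo-5-[(tert-butyldimethylsilyl)oxy]phenyl}boronic acid
Product: 8 methyl 4-{3-bromo-5-[(tert-butyldimethylsilyl)oxy]phenoxy}-3,5-bis[(tert-butyldimethylsilyl)oxy]benzoate
Conditions: Cu(OAc)2 (2 equiv), pyridine, 4 Å molecular sieves, CH2Cl2, dry air, 25 °C
Reagents that add atoms: none
Why: Chan–Lam O-arylation, in which the aryl group passes from boron to divalent copper and C–O reductive elimination from a trivalent copper aryl phenoxide forms the diaryl ether at room temperature, conditions that spare silyl ethers and the C–Br bond and are known to tolerate phenols with two ortho substituents.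

Step 5
Reactants: 8 methyl 4-{3-bromo-5-[(tert-butyldimethylsilyl)oxy]phenoxy}-3,5-bis[(tert-butyldimethylsilyl)oxy]benzoate; 9 1-bromo-5-chloropentane
Product: 12 1-(4-{3-bromo-5-[(tert-butyldimethylsilyl)oxy]phenoxy}-3,5-bis[(tert-butyldimethylsilyl)oxy]phenyl)-6-chlorohexan-1-one, via Grignard reagent 10 (not isolated), via Weinreb amide 11 (not isolated)
Conditions: 9, Mg, THF, 25 °C (gives 10); separately 8, MeNH(OMe)·HCl (1.5 equiv), i-PrMgCl (3.0 equiv), THF, −20 °C (gives 11); then 10, −20 → 0 °C; aq NH4Cl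
Reagents that add atoms: magnesium `[Mg]` (held only in 10); N,O-dimethylhydroxylamine hydrochloride `CNOC.Cl` (held only in 11)
Why: One-pot Weinreb ketone synthesis, in which the magnesium amide turns the ester into amide 11 and Grignard reagent 10 (formed at the C–Br bond of 9 only) adds once, while the aryl bromide and alkyl chloride are inert at these temperatures.

Step 6
Reactants: 12 the 6-chlorohexan-1-one
Product: 13 (1R)-1-(4-{3-bromo-5-[(tert-butyldimethylsilyl)oxy]phenoxy}-3,5-bis[(tert-butyldimethylsilyl)oxy]phenyl)-6-chlorohexan-1-ol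
Conditions: (S)-2-methyl-CBS-oxazaborolidine (15 mol %), BH3·SMe2, THF, −20 °C; MeOH
Reagents that add atoms: none
Why: Corey–Bakshi–Shibata reduction, in which the (S)-oxazaborolidine holds the ketone with the aryl group as the large substituent and delivers hydride to the face that gives the (R)-carbinol, the same sense as acetophenone to (R)-1-phenylethanol.

Step 7
Reactants: 13 the (R)-chlorohexanol
Product: 14 tert-butyl{[(1R)-1-(4-{3-bromo-5-[(tert-butyldimethylsilyl)oxy]phenoxy}-3,5-bis[(tert-butyldimethylsilyl)oxy]phenyl)-6-chlorohexyl]oxy}dimethylsilane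
Conditions: TBSOTf, 2,6-lutidine, CH2Cl2, −78 → 0 °C
Reagents that add atoms: tert-butyldimethylsilyl trifluoromethanesulfonate `CC(C)(C)[Si](C)(C)OS(=O)(=O)C(F)(F)F`
Why: Silylation of the secondary benzylic alcohol under non-ionising basic conditions, so the stereocentre is not touched and the alkoxide can no longer compete in step 13.

Step 8
Reactants: 14 the (R)-chloride tetrakis-silyl ether
Product: 15 the (R)-sulfone: 14 with Cl replaced by phenylsulfonyl, i.e. the 6-(phenylsulfonyl)-1-[(tert-butyldimethylsilyl)oxy]hexyl arm on ring B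
Conditions: PhSO2Na, Bu4NI (cat.), DMF, 70 °C
Reagents that add atoms: sodium benzenesulfinate `[Na+].[O-]S(=O)c1ccccc1`
Why: SN2 displacement of the primary chloride by the sulfur atom of the sulfinate (iodide catalysis) gives the sulfone directly, with the aryl bromide and silyl ethers inert to this weakly basic salt.

Step 9
Reactants: 16 prop-2-yn-1-ol; 17 5-bromopent-1-ene
Product: 19 oct-7-en-2-yn-1-ol, via dilithiated propargyl alcohol 18 (not isolated)
Conditions: n-BuLi (2.1 equiv), THF/DMPU, −78 → 0 °C; 17, 0 → 25 °C; H2O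
Reagents that add atoms: n-butyllithium `[Li]CCCC` (lithium held only in 18)
Why: Alkylation of the propargyl alcohol dianion occurs at the acetylide carbon, which is far more nucleophilic than the lithium alkoxide toward a primary bromide.

Step 10
Reactants: 19 oct-7-en-2-yn-1-ol; 15 the (R)-sulfone aryl bromide
Product: 21 8-(3-{2,6-bis[(tert-butyldimethylsilyl)oxy]-4-[(1R)-1-[(tert-butyldimethylsilyl)oxy]-6-(phenylsulfonyl)hexyl]phenoxy}-5-[(tert-butyldimethylsilyl)oxy]phenyl)oct-2-yn-1-ol, via bis(9-BBN) adduct 20 (not isolated)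
Conditions: 19, 9-BBN (2.2 equiv), THF, 0 → 25 °C; then 15, Pd(OAc)2 (5 mol %), SPhos (10 mol %), K3PO4·H2O, THF, 40 °C
Reagents that add atoms: 9-borabicyclo[3.3.1]nonane `B1C2CCCC1CCC2` (boron held only in 20)
Why: 9-BBN hydroborates the terminal alkene anti-Markovnikov much faster than the internal alkyne (the OH is capped as a borinate), and B-alkyl Suzuki–Miyaura coupling on zerovalent palladium joins the primary alkyl group to the ring A bromide under a mild base that spares the aryl silyl ethers.

Step 11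
Reactants: 21 the propargylic alcohol
Product: 22 (2Z)-8-(3-{2,6-bis[(tert-butyldimethylsilyl)oxy]-4-[(1R)-1-[(tert-butyldimethylsilyl)oxy]-6-(phenylsulfonyl)hexyl]phenoxy}-5-[(tert-butyldimethylsilyl)oxy]phenyl)oct-2-en-1-ol
Conditions: H2 (1 atm), Lindlar catalyst (Pd on CaCO3, poisoned with Pb(OAc)2), quinoline, EtOAc, 25 °C
Reagents that add atoms: none
Why: Lindlar semihydrogenation delivers both hydrogens to one face of the alkyne on the poisoned palladium surface and so sets the (Z)-alkene, with sulfone and silyl ethers unaffected.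

Step 12
Reactants: 22 the (Z)-allylic alcohol
Product: 24 the (Z)-allylic chloride: 22 with OH replaced by Cl, via allylic mesylate 23 (not isolated)
Conditions: MsCl, 2,4,6-collidine, LiCl, DMF, 0 °C
Reagents that add atoms: lithium chloride `[Li+].[Cl-]`; methanesulfonyl chloride `CS(=O)(=O)Cl` (held only in 23)
Why: Mesylation and in situ SN2 displacement by chloride at the primary carbon give the allylic chloride without allylic transposition or loss of (Z)-geometry.

Step 13
Reactants: 24 the (Z)-allylic chloride sulfone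
Product: 26 the 22-membered macrocyclic sulfone (tetrakis-TBS ether, phenylsulfonyl on C6′, (R) at C1′, (Z)-C8′=C9′, both epimers at C6′), via potassium sulfonyl carbanion 25 (not isolated)
Conditions: KN(SiMe3)2 (1.5 equiv), THF (0.001 M), −78 → 0 °C
Reagents that add atoms: potassium bis(trimethylsilyl)amide `C[Si](C)(C)[N-][Si](C)(C)C.[K+]` (potassium held only in 25)
Why: KN(SiMe3)2 removes a proton from C6′ next to the sulfone to give carbanion 25, which attacks the primary allylic carbon C7′ in an intramolecular SN2 displacement of chloride and so forms the C6′–C7′ bond. The closest known reaction type is the macrocyclisation of sulfone-stabilised carbanions onto allylic halides, used for 14-membered and larger carbocycles. The one ring closed is the 22-membered macrocycle, formed in the exo-tet mode (22-exo-tet, the C–Cl bond lying outside the new ring). The only new stereocentre is the sulfonyl-bearing C6′; nothing controls it, both epimers are expected and step 14 erases it, while the (R)-carbinol centre is remote and not acidic. The step needs ring closure over oligomerisation (secured by 0.001 M dilution), attack at C7′ over attack at the far alkene carbon (secured by the unhindered primary terminus and the soft stabilised carbanion), and retention of the (Z)-geometry (secured because no metal allyl or allyl cation intervenes). The only acidic C–H in 24 is the one next to the sulfone, since every hydroxyl is capped as a silyl ether.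

Step 14
Reactants: 26 the macrocyclic sulfone
Product: 27 the tetrakis-TBS ether of the target macrocycle
Conditions: Na(Hg) (6 % Na), Na2HPO4, MeOH/THF, −20 → 0 °C
Reagents that add atoms: none
Why: Reductive desulfonylation by electron transfer cleaves the C–S bond and methanol protonates C6′, which is homoallylic so the alkene is neither moved nor isomerised, and both epimers converge on one compound (any phenolic silyl ether lost here converges in step 15).

Step 15
Reactants: 27 the tetrakis-TBS macrocycle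
Product: 28 CNP0316989.2, the target
Conditions: Bu4NF, AcOH, THF, argon, 0 → 25 °C
Reagents that add atoms: none
Why: Buffered fluoride cleaves the three aryl and the one benzylic silyl ether without acid, so the electron-rich benzylic (R)-carbinol cannot ionise and the (Z)-alkene is untouched.

Compound list
1 | methyl gallate | `COC(=O)c1cc(O)c(O)c(O)c1` | starting material
2 | methyl 3,5-bis[(tert-butyldimethylsilyl)oxy]-4-hydroxybenzoate | `COC(=O)c1cc(O[Si](C)(C)C(C)(C)C)c(O)c(O[Si](C)(C)C(C)(C)C)c1` | intermediate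
3 | 3,5-dibromophenol | `Oc1cc(Br)cc(Br)c1` | starting material
4 | tert-butyl(3,5-dibromophenoxy)dimethylsilane | `CC(C)(C)[Si](C)(C)Oc1cc(Br)cc(Br)c1` | intermediate
5 | {3-bromo-5-[(tert-butyldimethylsilyl)oxy]phenyl}lithium | `CC(C)(C)[Si](C)(C)Oc1cc(Br)cc([Li])c1` | intermediate
6 | lithium {3-bromo-5-[(tert-butyldimethylsilyl)oxy]phenyl}tri(propan-2-yloxy)borate | `[Li+].CC(C)O[B-](OC(C)C)(OC(C)C)c1cc(Br)cc(O[Si](C)(C)C(C)(C)C)c1` | intermediate
7 | {3-bromo-5-[(tert-butyldimethylsilyl)oxy]phenyl}boronic acid | `OB(O)c1cc(Br)cc(O[Si](C)(C)C(C)(C)C)c1` | intermediate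
8 | methyl 4-{3-bromo-5-[(TBS)oxy]phenoxy}-3,5-bis[(TBS)oxy]benzoate | `COC(=O)c1cc(O[Si](C)(C)C(C)(C)C)c(Oc2cc(Br)cc(O[Si](C)(C)C(C)(C)C)c2)c(O[Si](C)(C)C(C)(C)C)c1` | intermediate
9 | 1-bromo-5-chloropentane | `ClCCCCCBr` | starting material
10 | (5-chloropentyl)magnesium bromide | `ClCCCCC[Mg]Br` | intermediate
11 | 4-{3-bromo-5-[(TBS)oxy]phenoxy}-3,5-bis[(TBS)oxy]-N-methoxy-N-methylbenzamide | `CON(C)C(=O)c1cc(O[Si](C)(C)C(C)(C)C)c(Oc2cc(Br)cc(O[Si](C)(C)C(C)(C)C)c2)c(O[Si](C)(C)C(C)(C)C)c1` | intermediate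
12 | 1-(4-{3-bromo-5-[(TBS)oxy]phenoxy}-3,5-bis[(TBS)oxy]phenyl)-6-chlorohexan-1-one | `ClCCCCCC(=O)c1cc(O[Si](C)(C)C(C)(C)C)c(Oc2cc(Br)cc(O[Si](C)(C)C(C)(C)C)c2)c(O[Si](C)(C)C(C)(C)C)c1` | intermediate
13 | (1R)-1-(4-{3-bromo-5-[(TBS)oxy]phenoxy}-3,5-bis[(TBS)oxy]phenyl)-6-chlorohexan-1-ol | `CC(C)(C)[Si](C)(C)Oc1cc(Br)cc(c1)Oc1c(O[Si](C)(C)C(C)(C)C)cc(cc1O[Si](C)(C)C(C)(C)C)[C@H](O)CCCCCCl` | intermediate
14 | (R)-TBS ether of 13 | `CC(C)(C)[Si](C)(C)Oc1cc(Br)cc(c1)Oc1c(O[Si](C)(C)C(C)(C)C)cc(cc1O[Si](C)(C)C(C)(C)C)[C@H](O[Si](C)(C)C(C)(C)C)CCCCCCl` | intermediate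
15 | (R)-sulfone: ring A bromide carrying the 6-(phenylsulfonyl)-1-[(TBS)oxy]hexyl arm on ring B | `CC(C)(C)[Si](C)(C)Oc1cc(Br)cc(c1)Oc1c(O[Si](C)(C)C(C)(C)C)cc(cc1O[Si](C)(C)C(C)(C)C)[C@H](O[Si](C)(C)C(C)(C)C)CCCCCS(=O)(=O)c1ccccc1` | intermediate
16 | prop-2-yn-1-ol | `C#CCO` | starting material
17 | 5-bromopent-1-ene | `C=CCCCBr` | starting material
18 | lithium 3-lithioprop-2-yn-1-olate | `[Li]C#CCO[Li]` | intermediate
19 | oct-7-en-2-yn-1-ol | `C=CCCCC#CCO` | intermediate
20 | 9-{8-[(9-borabicyclo[3.3.1]nonan-9-yl)oxy]oct-6-yn-1-yl}-9-borabicyclo[3.3.1]nonane | `C(#CCCCCCB1C2CCCC1CCC2)COB1C2CCCC1CCC2` | intermediate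
21 | 8-(3-{2,6-bis[(TBS)oxy]-4-[(1R)-1-[(TBS)oxy]-6-(phenylsulfonyl)hexyl]phenoxy}-5-[(TBS)oxy]phenyl)oct-2-yn-1-ol | `CC(C)(C)[Si](C)(C)Oc1cc(CCCCCC#CCO)cc(c1)Oc1c(O[Si](C)(C)C(C)(C)C)cc(cc1O[Si](C)(C)C(C)(C)C)[C@H](O[Si](C)(C)C(C)(C)C)CCCCCS(=O)(=O)c1ccccc1` | intermediate
22 | (2Z)-oct-2-en-1-ol analogue of 21 | `CC(C)(C)[Si](C)(C)Oc1cc(CCCCC/C=C\CO)cc(c1)Oc1c(O[Si](C)(C)C(C)(C)C)cc(cc1O[Si](C)(C)C(C)(C)C)[C@H](O[Si](C)(C)C(C)(C)C)CCCCCS(=O)(=O)c1ccccc1` | intermediate
23 | (2Z)-allylic methanesulfonate of 22 | `CC(C)(C)[Si](C)(C)Oc1cc(CCCCC/C=C\COS(C)(=O)=O)cc(c1)Oc1c(O[Si](C)(C)C(C)(C)C)cc(cc1O[Si](C)(C)C(C)(C)C)[C@H](O[Si](C)(C)C(C)(C)C)CCCCCS(=O)(=O)c1ccccc1` | intermediate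
24 | (2Z)-allylic chloride: 22 with OH replaced by Cl | `CC(C)(C)[Si](C)(C)Oc1cc(CCCCC/C=C\CCl)cc(c1)Oc1c(O[Si](C)(C)C(C)(C)C)cc(cc1O[Si](C)(C)C(C)(C)C)[C@H](O[Si](C)(C)C(C)(C)C)CCCCCS(=O)(=O)c1ccccc1` | intermediate
25 | potassium salt of 24 deprotonated at the carbon next to sulfur | `CC(C)(C)[Si](C)(C)Oc1cc(CCCCC/C=C\CCl)cc(c1)Oc1c(O[Si](C)(C)C(C)(C)C)cc(cc1O[Si](C)(C)C(C)(C)C)[C@H](O[Si](C)(C)C(C)(C)C)CCCC[CH-]S(=O)(=O)c1ccccc1.[K+]` | intermediate
26 | 22-membered macrocyclic sulfone: tetrakis-TBS ether of the target with phenylsulfonyl on C6′; (R) at C1′, (Z)-alkene, both epimers at C6′ | `CC(C)(C)[Si](C)(C)Oc1cc2cc(c1)Oc1c(O[Si](C)(C)C(C)(C)C)cc(cc1O[Si](C)(C)C(C)(C)C)[C@H](O[Si](C)(C)C(C)(C)C)CCCCC(S(=O)(=O)c1ccccc1)C/C=C\CCCCC2` | intermediate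
27 | tetrakis-TBS ether of the target macrocycle; (R) at C1′, (Z)-alkene | `CC(C)(C)[Si](C)(C)Oc1cc2cc(c1)Oc1c(O[Si](C)(C)C(C)(C)C)cc(cc1O[Si](C)(C)C(C)(C)C)[C@H](O[Si](C)(C)C(C)(C)C)CCCCCC/C=C\CCCCC2` | intermediate
28 | CNP0316989.2: 22-membered diaryl ether macrocycle with one phenol on ring A, two phenols on ring B flanking the ether oxygen, an (R)-benzylic carbinol and a (Z)-alkene | `Oc1cc2cc(c1)Oc1c(O)cc(cc1O)[C@H](O)CCCCCC/C=C\CCCCC2` | target

Total step count: 15 steps.
Longest linear sequence: 13 steps (3 → 4 → 7 → 8 → 12 → 13 → 14 → 15 → 21 → 22 → 24 → 26 → 27 → 28; steps 2–8 and 10–15).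

Steps most likely to fail

Step 13. Ring closure may lose to intermolecular alkylation, to attack at the far alkene carbon, or to base-induced elimination and geometric erosion at the (Z)-allylic chloride. The fallback sets out from compound 21. An Appel reaction (CBr4, PPh3, CH2Cl2, 0 °C) should give the propargylic bromide F1. KN(SiMe3)2 in THF at 0.001 M (−78 → 0 °C) should then close the same C6′–C7′ bond by SN2 at the propargylic carbon to give the macrocyclic cycloalkyne sulfone F2. In this variant no alkene geometry is at risk during ring closure and the alkyne disfavours the transposed (allenic) pathway. Lindlar semihydrogenation of the unstrained 22-membered cycloalkyne (H2, Lindlar catalyst, quinoline, EtOAc) comes back to the route at compound 26.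

Step 4. Transfer of the aryl group to copper and C–O bond formation at the doubly ortho-flanked, ester-deactivated phenol may be too slow, so that protodeboronation and homocoupling consume the boronic acid. The fallback sets out from compound 7. Treatment with 1-(diacetoxyiodo)-4-methoxybenzene and BF3·OEt2 (CH2Cl2, 0 °C), then aqueous NaBF4, should give the diaryliodonium salt {3-bromo-5-[(TBS)oxy]phenyl}(4-methoxyphenyl)iodonium tetrafluoroborate F3. The sodium phenoxide of 2 (NaH, THF, 0 °C) should then be O-arylated by it at 25 °C without any metal catalyst; the electron-richer anisyl group stays on iodine. This comes back to the route at compound 8.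

Step 1. Regiocontrol of the silylation may be poor if silyl migration does not equilibrate, giving mixtures of 3,4- and 3,5-bis-silyl and tris-silyl ethers. The fallback sets out from compound 1. The most acidic 4-OH should be benzylated selectively (BnBr, KHCO3, DMF, 25 °C) to methyl 4-(benzyloxy)-3,5-dihydroxybenzoate F4. The two remaining phenols are silylated (TBSCl, imidazole, DMF) to methyl 4-(benzyloxy)-3,5-bis[(TBS)oxy]benzoate F5. Hydrogenolysis of the benzyl ether (H2, Pd/C, EtOAc) comes back to the route at compound 2.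

Further compounds
F1 | step 13 | propargylic bromide: 21 with OH replaced by Br | `CC(C)(C)[Si](C)(C)Oc1cc(CCCCCC#CCBr)cc(c1)Oc1c(O[Si](C)(C)C(C)(C)C)cc(cc1O[Si](C)(C)C(C)(C)C)[C@H](O[Si](C)(C)C(C)(C)C)CCCCCS(=O)(=O)c1ccccc1`
F2 | step 13 | macrocyclic cycloalkyne sulfone: 26 with C8′≡C9′ in place of the (Z)-alkene | `CC(C)(C)[Si](C)(C)Oc1cc2cc(c1)Oc1c(O[Si](C)(C)C(C)(C)C)cc(cc1O[Si](C)(C)C(C)(C)C)[C@H](O[Si](C)(C)C(C)(C)C)CCCCC(S(=O)(=O)c1ccccc1)CC#CCCCCC2`
F3 | step 4 | {3-bromo-5-[(TBS)oxy]phenyl}(4-methoxyphenyl)iodonium tetrafluoroborate | `COc1ccc(cc1)[I+]c1cc(Br)cc(O[Si](C)(C)C(C)(C)C)c1.F[B-](F)(F)F`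
F4 | step 1 | methyl 4-(benzyloxy)-3,5-dihydroxybenzoate | `COC(=O)c1cc(O)c(OCc2ccccc2)c(O)c1`
F5 | step 1 | methyl 4-(benzyloxy)-3,5-bis[(TBS)oxy]benzoate | `COC(=O)c1cc(O[Si](C)(C)C(C)(C)C)c(OCc2ccccc2)c(O[Si](C)(C)C(C)(C)C)c1`
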